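## The problem

1. Morusyunnansin E (14) is a (2S)-flavan. Ring A (C4a–C8a) is fused to pyran ring C (O1, C2, C3, C4). C2 carries the 2,4-dihydroxyphenyl ring B, C7 an OMe group, and C8 an (E)-4-hydroxy-3-methylbut-2-enyl chain (C1''–C4'').
2. Ring A is 1,2,3,4-tetrasubstituted, with the C8 chain wedged between O1 and the C7 oxygen. Substitution or rearrangement on simple resorcinols reaches this pattern only with regiochemical losses.
3. C2 is the only stereocentre, so no other centre can control it, and a reagent or catalyst must set it.
4. C2 is also fragile: C2–O1 is a benzylic aryl ether on a ring with OH ortho (C2') and para (C4'), so acid or base can open it through a quinone methide and racemise it. This argues for setting C2 late and touching it little afterwards.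
5. The C2''=C3'' alkene and its primary allylic alcohol forbid catalytic hydrogenation, benzyl-ether hydrogenolysis and strong acid. The E geometry must be made deliberately, and two phenols and one alcohol must end free beside one methyl ether.
6. The feature exploited is the same array that makes C2 labile. O1 on C2, together with the C2' and C4' oxygens of ring B, stabilises a positive charge at C2 so well that, at full unsaturation of C2–C3–C4, rings A and C become the flat, achiral, aromatic 1-benzopyrylium (flavylium) ion. The C2'–OH, three atoms from C2, can anchor a chiral counter-anion by a hydrogen bond.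
7. A second feature: rings A and C, with C7–OMe, the five-carbon chain on C8 and an oxidised C2, are present intact in the commercial coumarin osthole (1).

## Retrosynthesis

**14 ⇒ 13.** Only two O–Si bonds are cut (C4'–O–TIPS and C4''–O–TBS). Silyl groups are chosen because buffered fluoride is neither acidic nor hydrogenolytic. Compound 13 already has the C2'–OH free. The forward step must avoid phenoxide-driven opening of C2–O1.

**13 ⇒ 9 (key cut).** The bonds removed are C4–H, C3–H and C2–H, which come from two hydrides and one proton. The chain runs 13 ⇐ chroman-2-ylium ion 12 ⇐ enol ether 11 ⇐ flavylium ion 10 ⇐ hemiketal 9, which is in ring–chain equilibrium with (Z)-enone 8.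
- The neighbouring cuts (O1–C2 or C2–C1') require a stereospecific event at a carbon that ionises easily. Cutting C–H bonds puts the stereodetermining event on the cation itself, so the ease of ionisation works for the plan.
- Metal-catalysed hydrogenation of the same unsaturation would also saturate C2''=C3''. A dihydropyridine hydride donor attacks only cations.
- Precursor 9 has no fixed stereocentre. Both C2 epimers and 8 collapse to the one planar ion 10.
- The forward reaction must deliver hydride to C4 first and then to C2, attack the Re face of C2 in 12, and leave 13 un-ionised.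

**9 ⇒ 4 + 7.** The C2–C1' bond is cut, giving the lactone carbonyl of coumarin 4 and the aryl dianion 7. This is the only skeletal C–C bond the route has to make. The endocyclic cis C3=C4 of the coumarin ensures that the adduct is born as the Z-enone 8, the geometry that can close to 9. The forward reaction must be a single 1,2-addition.

**7 ⇒ 6 ⇒ 5.** Dianion 7 comes from bromophenol 6 by deprotonation and bromine–lithium exchange. Bromophenol 6 comes from 4-bromoresorcinol (5) by silylating the hydroxyl remote from bromine. Capping C4'–O leaves C2'–OH as the only acidic anchor near C2, weakens the para donor that would help 13 re-ionise, and makes the substrate soluble in toluene.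

**4 ⇒ 3 ⇒ 2 ⇒ 1.** The C4''–O bond is cut. Silyl ether 4 comes from alcohol 3, 3 from enal 2, and 2 from osthole (1) by E-selective allylic C–H oxidation. Taking ring A ready-made from 1 removes the whole regiochemical problem of C8. The oxidation is done early, on the robust electron-poor coumarin rather than on an electron-rich flavan.

## Roads not taken

**Alternative 1** (the most obvious): cut O1–C2.
- Forward: aldol union of a ring-A aldehyde with a ring-B methyl ketone, followed by saturation, leads to ketone A1. Asymmetric ketone reduction gives (R)-alcohol A2. A Mitsunobu reaction closes the ring with inversion, and the side chain is oxidised afterwards.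
- Why the chosen plan is better:
  - Displacement at a carbinol carbon bearing a 2,4-dioxygenated aryl group competes with ionisation, so enantiopurity is at risk in the ring closure itself.
  - Both ring-B phenols must be masked, and their acidic release comes after C2 is set.
  - The 3-prenylated ring-A aldehyde is not commercial and costs several steps with a regiochemical issue.
  - The allylic oxidation falls late, on an electron-rich flavan.
  - The step count is roughly double.

**Alternative 2:** cut O1–C2 and C3–C4 together.
- Forward: salicyl alcohol A3 is ionised to o-quinone methide A4, which undergoes an inverse-demand hetero-Diels–Alder reaction with styrene A5 under a chiral acid.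
- Why the chosen plan is better:
  - A4 has an unsubstituted methide terminus, so it is short-lived and prone to self-addition.
  - The new stereocentre forms at the styrene carbon in the ring-closing half of a stepwise process, far from where the catalyst binds A4.
  - A5 polymerises under acid.
  - A3 needs the same multistep construction of ring A that 1 makes unnecessary.

**Alternative 3:** cut C2–C1' at the chromanone level.
- Forward: asymmetric conjugate addition of boronic acid A7 to chromone A6 gives flavanone A8, and C4 is then deoxygenated.
- Why the chosen plan is better: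
  - A7 is ortho-substituted and electron-rich, so it transmetalates slowly and protodeboronates readily.
  - C2 of A8 racemises by retro-oxa-Michael opening.
  - Removing C4=O costs two or three reductive or acidic steps that endanger C2''=C3'' and C2.
  - A6 is not commercial.

Key step: step 6

Assumption: the sense of induction in step 6 follows the binding model given there. Both antipodes of the acid are commercial, so the (S)-acid would replace the (R)-acid if the model proves inverted.

## Steps

Step 1
Reactants: 1 osthole, 7-methoxy-8-(3-methylbut-2-enyl)-2H-chromen-2-one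
Product: 2 (E)-4-(7-methoxy-2-oxo-2H-chromen-8-yl)-2-methylbut-2-enal
Conditions: SeO2 (1.2 equiv), 1,4-dioxane–H2O (50:1), 90 °C
Reagents that add atoms: selenium dioxide, O=[Se]=O
Why: Riley allylic oxidation; the ene reaction and [2,3]-shift act at the more substituted alkene terminus and select the methyl group trans to the chain, which should give the E-enal. The electron-poor coumarin C3=C4 and the aryl ether are inert.

Step 2
Reactants: 2 (E)-4-(7-methoxy-2-oxo-2H-chromen-8-yl)-2-methylbut-2-enal
Product: 3 8-[(E)-4-hydroxy-3-methylbut-2-enyl]-7-methoxy-2H-chromen-2-one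
Conditions: NaBH4, CeCl3·7H2O, MeOH, −20 °C
Reagents that add atoms: none
Why: Luche 1,2-reduction of the enal is much faster than any attack on the conjugated lactone at this temperature, and the E geometry is untouched.

Step 3
Reactants: 3 8-[(E)-4-hydroxy-3-methylbut-2-enyl]-7-methoxy-2H-chromen-2-one
Product: 4 8-[(E)-4-(tert-butyldimethylsilyloxy)-3-methylbut-2-enyl]-7-methoxy-2H-chromen-2-one
Conditions: TBSCl, imidazole, CH2Cl2, 0 °C → rt
Reagents that add atoms: tert-butyldimethylsilyl chloride, CC(C)(C)[Si](C)(C)Cl
Why: Standard silylation of a primary alcohol removes the only acidic proton before the organolithium step and adds lipophilicity for step 6.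

Step 4
Reactants: 5 4-bromobenzene-1,3-diol (4-bromoresorcinol)
Product: 6 2-bromo-5-(triisopropylsilyloxy)phenol
Conditions: TIPSCl (1.0 equiv), imidazole, CH2Cl2–DMF, −20 → 0 °C
Reagents that add atoms: triisopropylsilyl chloride, CC(C)[Si](Cl)(C(C)C)C(C)C
Why: Sterically governed monosilylation; the hydroxyl next to bromine is shielded and engaged in an O–H···Br contact, so the bulky chlorosilane should take the remote hydroxyl para to bromine.

Step 5
Reactants: 6 2-bromo-5-(triisopropylsilyloxy)phenol; 4 8-[(E)-4-(tert-butyldimethylsilyloxy)-3-methylbut-2-enyl]-7-methoxy-2H-chromen-2-one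
Product: 9 2-[2-hydroxy-4-(triisopropylsilyloxy)phenyl]-7-methoxy-8-[(E)-4-(tert-butyldimethylsilyloxy)-3-methylbut-2-enyl]-2H-chromen-2-ol (racemic labile hemiketal), via dilithio reagent 7 (not isolated), via open (Z)-enone tautomer 8 (not isolated)
Conditions: 6 (1.15 equiv), n-BuLi (2.0 equiv per 6), Et2O, −78 → 0 °C; then 4, THF, −78 °C; AcOH, −78 °C → rt; crude product used at once
Reagents that add atoms: none
Why: 1,2-Addition of a hard aryllithium to a coumarin carbonyl is the classical entry to 2-arylbenzopyrylium precursors, here with an o-lithiophenoxide made by deprotonation and Br–Li exchange. The ring-opened bis-phenoxide is deactivated towards a second addition by its ortho-phenoxide donor. The cis C3=C4 inherited from the ring lets protonated 8 close to 9.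

Step 6
Reactants: 9 2-[2-hydroxy-4-(triisopropylsilyloxy)phenyl]-7-methoxy-8-[(E)-4-(tert-butyldimethylsilyloxy)-3-methylbut-2-enyl]-2H-chromen-2-ol
Product: 13 (2S)-2-[2-hydroxy-4-(triisopropylsilyloxy)phenyl]-7-methoxy-8-[(E)-4-(tert-butyldimethylsilyloxy)-3-methylbut-2-enyl]chroman, via flavylium phosphate ion pair 10 (not isolated), via 4H-flavene 11 (not isolated), via chroman-2-ylium ion 12 (not isolated)
Conditions: (R)-TRIP [(R)-3,3'-bis(2,4,6-triisopropylphenyl)-1,1'-binaphthyl-2,2'-diyl hydrogen phosphate] (10 mol %), Hantzsch ester (diethyl 2,6-dimethyl-1,4-dihydropyridine-3,5-dicarboxylate, 2.3 equiv), 5 Å MS, toluene, −20 → 0 °C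
Reagents that add atoms: none
Why: Proposed new method: the acid ionises 9 (both C2 epimers, and 8 through 9) to the aromatic flavylium ion 10, held to the chiral phosphate by the C2'–OH hydrogen bond; the dihydropyridine, bound through N–H to the phosphoryl oxygen, delivers hydride to the open C4 to give the achiral enol ether 11, the acid protonates C3 to give the chroman-2-ylium/o-quinone methide 12, and a second hydride at C2 gives 13. The closest known reaction types are the phosphoric acid/Hantzsch ester cascade reduction of 2-substituted quinolines (1,4-hydride, protonation, 1,2-hydride), the 1,4-reduction of 1-benzopyrylium ions generated from chromenols under the same catalysis, and the transfer hydrogenation of o-hydroxystyrenes through hydrogen-bonded o-quinone methides; new is their combination on a flavylium ion all the way to the flavan. No ring is formed, since the pyran ring comes from the coumarin and the open tautomer 8 re-enters by 6-exo-trig hemiketalisation. C2 is the only new stereocentre and is set under catalyst control in the last hydride transfer: the phosphate is anchored three atoms from C2 on the C2'–OH, the C8 chain beside O1 disfavours the ring-B rotamer that would put this anchor on the O1 side, and the 3,3'-aryl walls should leave the Re face of C2 open, which gives S. Chemoselectivity rests on the donor reducing only cations, so C2''=C3'', the silyl ethers and the arenes are untouched. C4-before-C2 regioselectivity follows from the shielding of C2 by ring B, and a stray hydride addition at C2 of 10 corrects itself because that adduct is itself a hydride donor that returns to 10. No achiral acid or counter-ion is present, so there is no racemic background path. Protonation of enol ether 11 is far easier than ionisation of the aryl ether in 13, which should protect the product at low temperature.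

Step 7
Reactants: 13 (2S)-2-[2-hydroxy-4-(triisopropylsilyloxy)phenyl]-7-methoxy-8-[(E)-4-(tert-butyldimethylsilyloxy)-3-methylbut-2-enyl]chroman
Product: 14 morusyunnansin E, 4-[(2S)-8-[(E)-4-hydroxy-3-methylbut-2-enyl]-7-methoxychroman-2-yl]benzene-1,3-diol
Conditions: TBAF/AcOH (1:1, 2.5 equiv), THF, 0 °C
Reagents that add atoms: none
Why: Fluoride cleaves both silyl ethers. The acetic acid buffer keeps the C4' oxygen protonated, so the phenoxide-driven quinone-methide opening of C2–O1 should not start, and C2 and the E alkene are preserved.

## Compound list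

1 | osthole, 7-methoxy-8-(3-methylbut-2-enyl)-2H-chromen-2-one | COc1ccc2ccc(=O)oc2c1CC=C(C)C | starting material
2 | (E)-4-(7-methoxy-2-oxo-2H-chromen-8-yl)-2-methylbut-2-enal | COc1ccc2ccc(=O)oc2c1C/C=C(\C)C=O | intermediate
3 | 8-[(E)-4-hydroxy-3-methylbut-2-enyl]-7-methoxy-2H-chromen-2-one | COc1ccc2ccc(=O)oc2c1C/C=C(\C)CO | intermediate
4 | 8-[(E)-4-(tert-butyldimethylsilyloxy)-3-methylbut-2-enyl]-7-methoxy-2H-chromen-2-one | COc1ccc2ccc(=O)oc2c1C/C=C(\C)CO[Si](C)(C)C(C)(C)C | intermediate
5 | 4-bromobenzene-1,3-diol | Oc1ccc(Br)c(O)c1 | starting material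
6 | 2-bromo-5-(triisopropylsilyloxy)phenol | CC(C)[Si](Oc1ccc(Br)c(O)c1)(C(C)C)C(C)C | intermediate
7 | lithium 2-lithio-5-(triisopropylsilyloxy)phenoxide | [Li]Oc1cc(O[Si](C(C)C)(C(C)C)C(C)C)ccc1[Li] | intermediate
8 | (Z)-3-[2-hydroxy-4-methoxy-3-[(E)-4-(tert-butyldimethylsilyloxy)-3-methylbut-2-enyl]phenyl]-1-[2-hydroxy-4-(triisopropylsilyloxy)phenyl]prop-2-en-1-one | COc1ccc(/C=C\C(=O)c2ccc(O[Si](C(C)C)(C(C)C)C(C)C)cc2O)c(O)c1C/C=C(\C)CO[Si](C)(C)C(C)(C)C | intermediate
9 | 2-[2-hydroxy-4-(triisopropylsilyloxy)phenyl]-7-methoxy-8-[(E)-4-(tert-butyldimethylsilyloxy)-3-methylbut-2-enyl]-2H-chromen-2-ol (racemic) | COc1ccc2C=CC(O)(c3ccc(O[Si](C(C)C)(C(C)C)C(C)C)cc3O)Oc2c1C/C=C(\C)CO[Si](C)(C)C(C)(C)C | intermediate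
10 | corresponding 2-aryl-1-benzopyrylium (flavylium) cation, paired with the chiral phosphate (cation drawn) | COc1ccc2ccc(-c3ccc(O[Si](C(C)C)(C(C)C)C(C)C)cc3O)[o+]c2c1C/C=C(\C)CO[Si](C)(C)C(C)(C)C | intermediate
11 | corresponding 2-aryl-4H-chromene (flav-2-ene) | COc1ccc2CC=C(c3ccc(O[Si](C(C)C)(C(C)C)C(C)C)cc3O)Oc2c1C/C=C(\C)CO[Si](C)(C)C(C)(C)C | intermediate
12 | corresponding 2-arylchroman-2-ylium cation, paired with the chiral phosphate (cation drawn) | COc1ccc2CCC(c3ccc(O[Si](C(C)C)(C(C)C)C(C)C)cc3O)=[O+]c2c1C/C=C(\C)CO[Si](C)(C)C(C)(C)C | intermediate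
13 | (2S)-2-[2-hydroxy-4-(triisopropylsilyloxy)phenyl]-7-methoxy-8-[(E)-4-(tert-butyldimethylsilyloxy)-3-methylbut-2-enyl]chroman | COc1ccc2c(c1C/C=C(\C)CO[Si](C)(C)C(C)(C)C)O[C@H](c1ccc(O[Si](C(C)C)(C(C)C)C(C)C)cc1O)CC2 | intermediate
14 | morusyunnansin E | COc1ccc2c(c1C/C=C(\C)CO)O[C@H](c1ccc(O)cc1O)CC2 | target

## Step count and least certain steps

Total steps: 7. Longest linear sequence: 6 (1 → 2 → 3 → 4 → 9 → 13 → 14).

**Step 6 (key step, proposed new method).**
- The most likely failure is insufficient facial discrimination in the hydride transfer to 12, because O1 and C3H2 flank C2 with similar bulk and ring B can rotate.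
- Further risks are:
  - re-ionisation of C2–O1 in 13 under the acid, leading to racemisation or reductive opening of the pyran ring;
  - loss of the C4'–O silyl group at the cation stage;
  - thermal Z-to-E drift of 8, which takes material out of the funnel.
- The fallback uses known chemistry only. It sets out from 4 (with 5 for ring B) and returns at 14.
  - Catalytic copper hydride (Cu(OAc)2, a bisphosphine, PMHS, t-BuOH) reduces C3=C4 of 4 to the dihydrocoumarin F1.
  - MOMCl/i-Pr2NEt converts 5 into 1-bromo-2,4-bis(methoxymethoxy)benzene F2.
  - Bromine–lithium exchange on F2 and addition to F1 at −78 °C opens the lactone to the ketone F3.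
  - Asymmetric transfer hydrogenation (RuCl(p-cymene)[(R,R)-TsDPEN], HCO2H/Et3N) gives the (R)-alcohol F4.
  - Mitsunobu cyclisation (PPh3, DIAD) closes O1–C2 with inversion to the protected (S)-flavan F5.
  - TMSOTf/2,2'-bipyridyl followed by water removes the MOM groups under nearly neutral conditions, and buffered TBAF removes the silyl ether, giving 14.

**Step 5.**
- Bromine–lithium exchange on the electron-rich phenoxide may be slow and the dianion poorly soluble. A second aryl addition to the ring-opened enone, or conjugate addition at C4, may compete.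
- The fallback replaces the O,C-dianion by a masked mono-anion. It sets out from 6 and returns at 9.
  - Ethyl vinyl ether/PPTS gives the 1-ethoxyethyl ether F6.
  - Exchange with one equivalent of n-BuLi, transmetalation to cerium and addition to 4 gives the masked hemiketal F7.
  - PPTS in THF–H2O at rt releases the C2'–OH without touching the silyl ethers, giving 9.

**Step 7.**
- Transient phenoxide formation at C4' may trigger opening of C2–O1 and erode the enantiopurity.
- The fallback removes the silyl groups before the stereocentre exists. It sets out from 9 and returns at 14.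
  - Buffered TBAF converts 9 into the unprotected hemiketal F9.
  - F9 is subjected to the conditions of step 6 in a more polar medium (CHCl3–dioxane), making 14 directly in the last operation.
  - The cost is a second acidic hydroxyl (C4'–OH) competing for the phosphate.

**Step 4.**
- Silylation may occur at the hydroxyl next to bromine or at both hydroxyls, because that hydroxyl is the more acidic although the more hindered.
- The fallback protects both and releases one. It sets out from 5 and returns at 6.
  - Excess TIPSCl gives the bis-silyl ether F8.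
  - One equivalent of TBAF at −78 °C should cleave the silyl ether ortho to bromine first, since it belongs to the better phenoxide leaving group, giving 6.

**Step 1.**
- Conversion may be low, oxidation may go too far, the doubly activated C1'' methylene may be attacked, and selenium residues may persist.
- The fallback exchanges the alkene terminus instead of oxidising C–H. It sets out from 1 and returns at 2: cross-metathesis of the prenyl group with methacrolein (second-generation Hoveyda–Grubbs catalyst, CH2Cl2, 40 °C) should give the E-enal 2 directly.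

## Further compounds

F1 | step 6 | 8-[(E)-4-(tert-butyldimethylsilyloxy)-3-methylbut-2-enyl]-7-methoxychroman-2-one | COc1ccc2CCC(=O)Oc2c1C/C=C(\C)CO[Si](C)(C)C(C)(C)C
F2 | step 6 | 1-bromo-2,4-bis(methoxymethoxy)benzene | COCOc1ccc(Br)c(OCOC)c1
F3 | step 6 | 1-[2,4-bis(methoxymethoxy)phenyl]-3-[2-hydroxy-4-methoxy-3-[(E)-4-(tert-butyldimethylsilyloxy)-3-methylbut-2-enyl]phenyl]propan-1-one | COCOc1ccc(C(=O)CCc2ccc(OC)c(C/C=C(\C)CO[Si](C)(C)C(C)(C)C)c2O)c(OCOC)c1
F4 | step 6 | (1R)-1-[2,4-bis(methoxymethoxy)phenyl]-3-[2-hydroxy-4-methoxy-3-[(E)-4-(tert-butyldimethylsilyloxy)-3-methylbut-2-enyl]phenyl]propan-1-ol | COCOc1ccc([C@H](O)CCc2ccc(OC)c(C/C=C(\C)CO[Si](C)(C)C(C)(C)C)c2O)c(OCOC)c1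
F5 | step 6 | (2S)-2-[2,4-bis(methoxymethoxy)phenyl]-7-methoxy-8-[(E)-4-(tert-butyldimethylsilyloxy)-3-methylbut-2-enyl]chroman | COc1ccc2c(c1C/C=C(\C)CO[Si](C)(C)C(C)(C)C)O[C@H](c1ccc(OCOC)cc1OCOC)CC2
F6 | step 5 | 1-bromo-2-(1-ethoxyethoxy)-4-(triisopropylsilyloxy)benzene | CCOC(C)Oc1cc(O[Si](C(C)C)(C(C)C)C(C)C)ccc1Br
F7 | step 5 | 2-[2-(1-ethoxyethoxy)-4-(triisopropylsilyloxy)phenyl]-7-methoxy-8-[(E)-4-(tert-butyldimethylsilyloxy)-3-methylbut-2-enyl]-2H-chromen-2-ol | COc1ccc2C=CC(O)(c3ccc(O[Si](C(C)C)(C(C)C)C(C)C)cc3OC(C)OCC)Oc2c1C/C=C(\C)CO[Si](C)(C)C(C)(C)C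
F8 | step 4 | 1-bromo-2,4-bis(triisopropylsilyloxy)benzene | CC(C)[Si](Oc1ccc(Br)c(O[Si](C(C)C)(C(C)C)C(C)C)c1)(C(C)C)C(C)C
F9 | step 7 | 2-(2,4-dihydroxyphenyl)-8-[(E)-4-hydroxy-3-methylbut-2-enyl]-7-methoxy-2H-chromen-2-ol | COc1ccc2C=CC(O)(c3ccc(O)cc3O)Oc2c1C/C=C(\C)CO
F0 | step 1 | none | none
A1 | alternative 1 | 1-[2,4-bis(methoxymethoxy)phenyl]-3-[2-hydroxy-4-methoxy-3-(3-methylbut-2-enyl)phenyl]propan-1-one | COCOc1ccc(C(=O)CCc2ccc(OC)c(CC=C(C)C)c2O)c(OCOC)c1
A2 | alternative 1 | (1R)-1-[2,4-bis(methoxymethoxy)phenyl]-3-[2-hydroxy-4-methoxy-3-(3-methylbut-2-enyl)phenyl]propan-1-ol | COCOc1ccc([C@H](O)CCc2ccc(OC)c(CC=C(C)C)c2O)c(OCOC)c1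
A3 | alternative 2 | 6-(hydroxymethyl)-3-methoxy-2-[(E)-4-(tert-butyldimethylsilyloxy)-3-methylbut-2-enyl]phenol | OCc1ccc(OC)c(C/C=C(\C)CO[Si](C)(C)C(C)(C)C)c1O
A4 | alternative 2 | 3-methoxy-6-methylidene-2-[(E)-4-(tert-butyldimethylsilyloxy)-3-methylbut-2-enyl]cyclohexa-2,4-dien-1-one | C=C1C=CC(OC)=C(C/C=C(\C)CO[Si](C)(C)C(C)(C)C)C1=O
A5 | alternative 2 | 2-ethenyl-5-(triisopropylsilyloxy)phenol | C=Cc1ccc(O[Si](C(C)C)(C(C)C)C(C)C)cc1O
A6 | alternative 3 | 8-[(E)-4-(tert-butyldimethylsilyloxy)-3-methylbut-2-enyl]-7-methoxy-4H-chromen-4-one | COc1ccc2c(=O)ccoc2c1C/C=C(\C)CO[Si](C)(C)C(C)(C)C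
A7 | alternative 3 | [2,4-bis(methoxymethoxy)phenyl]boronic acid | COCOc1ccc(B(O)O)c(OCOC)c1
A8 | alternative 3 | (2S)-2-[2,4-bis(methoxymethoxy)phenyl]-8-[(E)-4-(tert-butyldimethylsilyloxy)-3-methylbut-2-enyl]-7-methoxychroman-4-one | COc1ccc2c(c1C/C=C(\C)CO[Si](C)(C)C(C)(C)C)O[C@H](c1ccc(OCOC)cc1OCOC)CC2=O
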